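## Retrosynthetic overview

1. 3β-Acetoxyagathic acid (29) ← diallyl ester 28 (deallylation, acetylation) ← enone 25 (1,4-reduction, then hydride delivery to C3 from the α-face) ← cycloadduct 24.
2. Key disconnection (labdane numbering): one thermal intramolecular Diels–Alder reaction of acyclic triene 22 forms the C5–C10 ring-fusion bond and the C3–C4 bond, and sets C3, C4, C5 and C10 from the single stereocenter C9.
3. Enabling feature: in ring A the C3 oxygen and the C4 carboxyl sit on adjacent carbons next to the fusion bond. Ring A is therefore the "ortho" adduct of a 1-silyloxydiene (C3=C2–C1=C10, with C10 carrying the future angular methyl) and a carboxyl-activated alkene (C4=C5), and the four ring-B carbons C6–C9 are the tether.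
4. Triene 22 ← skipped triene 15 by anti-SN2' chirality transfer (allylic picolinate 10 plus alkenyl Grignard reagent 14), then Still–Gennari olefination for the (Z)-dienophile. Picolinate 10 ← methyl geranate, whose (E)-enoate becomes the side chain unchanged.
5. Ring order: rings A and B are closed together in step 15 (A by the cycloaddition, B by the tether); no ring exists before it.

Key step: step 15

Remark: labdane numbering (C1–C20) is used for ring positions, and commercial methyl geranate is taken as the pure (2E)-isomer (a 2E/2Z mixture would be separated before use).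

## Route

Step 1
Reactants: 1 methyl (2E)-3,7-dimethylocta-2,6-dienoate (methyl geranate)
Product: 2 methyl (2E)-3-methyl-6-oxohex-2-enoate
Conditions: O3 (1 equiv), CH2Cl2/MeOH, −78 °C; then Me2S, −78 °C → rt
Reagents that add atoms: ozone, [O-][O+]=O
Why: Ozonolysis with reductive work-up; the electron-rich isopropylidene alkene is cleaved much faster than the ester-conjugated 2,3-alkene, so the (E)-enoate of the future side chain survives unchanged.

Step 2
Reactants: 2 methyl (2E)-3-methyl-6-oxohex-2-enoate; 3 ethyltriphenylphosphonium iodide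
Product: 5 methyl (2E,6Z)-7-iodo-3-methylocta-2,6-dienoate, via iodo ylide 4 (not isolated)
Conditions: 3, n-BuLi, THF, 0 °C; I2, −78 °C; NaN(SiMe3)2, −20 °C; then 2, −78 °C → rt
Reagents that add atoms: iodine, II
Why: Stork–Zhao-type Wittig olefination with the non-stabilized α-iodo ylide, which should give the (Z)-iodoalkene (iodine cis to the chain) at low temperature without touching the ester.

Step 3
Reactants: 5 methyl (2E,6Z)-7-iodo-3-methylocta-2,6-dienoate; 6 3-[(tert-butyldimethylsilyl)oxy]propanal
Product: 7 methyl (2E,6Z)-10-[(tert-butyldimethylsilyl)oxy]-8-hydroxy-3,7-dimethyldeca-2,6-dienoate (racemic at C8)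
Conditions: CrCl2 (4 equiv), NiCl2 (1 mol%), DMF, rt
Reagents that add atoms: none
Why: Nozaki–Hiyama–Kishi coupling; the alkenylchromium reagent forms with retention of alkene geometry and adds to the aldehyde only, the new carbinol being racemic at this point.

Step 4
Reactants: 7 methyl (2E,6Z)-10-[(tert-butyldimethylsilyl)oxy]-8-hydroxy-3,7-dimethyldeca-2,6-dienoate
Product: 8 methyl (2E,6Z)-10-[(tert-butyldimethylsilyl)oxy]-3,7-dimethyl-8-oxodeca-2,6-dienoate
Conditions: Dess–Martin periodinane, NaHCO3, CH2Cl2, 0 °C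
Reagents that add atoms: none
Why: Dess–Martin oxidation under buffered conditions removes the uncontrolled carbinol stereocenter and should not isomerize the (Z)-enone.

Step 5
Reactants: 8 methyl (2E,6Z)-10-[(tert-butyldimethylsilyl)oxy]-3,7-dimethyl-8-oxodeca-2,6-dienoate
Product: 9 methyl (2E,6Z,8S)-10-[(tert-butyldimethylsilyl)oxy]-8-hydroxy-3,7-dimethyldeca-2,6-dienoate
Conditions: (R)-2-methyl-CBS-oxazaborolidine (20 mol%), catecholborane, toluene, −78 °C; then MeOH, aq. NaOH wash
Reagents that add atoms: none
Why: Corey–Bakshi–Shibata reduction, in which the α-branched alkenyl group acts as the large substituent so that the (R)-catalyst should deliver hydride to the face giving the (8S)-alcohol, while catecholborane at low temperature leaves the alkenes and the ester alone.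

Step 6
Reactants: 9 methyl (2E,6Z,8S)-10-[(tert-butyldimethylsilyl)oxy]-8-hydroxy-3,7-dimethyldeca-2,6-dienoate
Product: 10 methyl (2E,6Z,8S)-10-[(tert-butyldimethylsilyl)oxy]-3,7-dimethyl-8-(pyridine-2-carbonyloxy)deca-2,6-dienoate
Conditions: picolinic acid, DCC, DMAP (cat.), CH2Cl2, 0 °C → rt
Reagents that add atoms: picolinic acid, OC(=O)c1ccccn1
Why: Steglich esterification installs the picolinoxy leaving group without breaking a bond at the stereocenter.

Step 7
Reactants: 11 2,3-dibromoprop-1-ene; 12 (1,3-dioxolan-2-ylmethyl)magnesium bromide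
Product: 13 2-(3-bromobut-3-en-1-yl)-1,3-dioxolane
Conditions: CuI (5 mol%), THF, 0 °C
Reagents that add atoms: none
Why: Copper-catalyzed allylic substitution of the allylic bromide by the Grignard reagent (direct and allylic-shift attack give the same product), the vinylic bromide being inert.

Step 8
Reactants: 10 methyl (2E,6Z,8S)-10-[(tert-butyldimethylsilyl)oxy]-3,7-dimethyl-8-(pyridine-2-carbonyloxy)deca-2,6-dienoate; 13 2-(3-bromobut-3-en-1-yl)-1,3-dioxolane
Product: 15 methyl (2E,6S,7E)-10-[(tert-butyldimethylsilyl)oxy]-6-[4-(1,3-dioxolan-2-yl)but-1-en-2-yl]-3,7-dimethyldeca-2,7-dienoate, via alkenyl Grignard reagent 14 (not isolated)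
Conditions: 13, Mg, THF, 50 °C; then CuBr·SMe2 (0.5 equiv), 10, THF, −40 → 0 °C
Reagents that add atoms: none
Why: Copper-mediated anti-SN2' allylic substitution of an allylic picolinate by an alkenyl Grignard reagent: chelation of magnesium by the picolinoxy group directs attack to the γ-carbon (C9) anti to the leaving group, and A(1,3) strain from the cis side chain holds the C1–H bond in the alkene plane, so the (8S)-carbinol center is converted into the (S)-configured C9 stereocenter and the (E)-C1=C10 alkene.

Step 9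
Reactants: 15 methyl (2E,6S,7E)-10-[(tert-butyldimethylsilyl)oxy]-6-[4-(1,3-dioxolan-2-yl)but-1-en-2-yl]-3,7-dimethyldeca-2,7-dienoate
Product: 16 methyl (2E,6S,7E)-10-[(tert-butyldimethylsilyl)oxy]-3,7-dimethyl-6-(5-oxopent-1-en-2-yl)deca-2,7-dienoate
Conditions: LiBF4, MeCN/H2O (98:2), rt
Reagents that add atoms: water, O
Why: Mild Lewis-acid hydrolysis of the dioxolane in wet acetonitrile, conditions chosen to leave the primary silyl ether, the skipped diene and the ester intact.

Step 10
Reactants: 16 methyl (2E,6S,7E)-10-[(tert-butyldimethylsilyl)oxy]-3,7-dimethyl-6-(5-oxopent-1-en-2-yl)deca-2,7-dienoate; 17 ethyl 2-[bis(2,2,2-trifluoroethoxy)phosphoryl]propanoate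
Product: 18 1-ethyl 12-methyl (2Z,7S,10E)-7-[(2E)-5-[(tert-butyldimethylsilyl)oxy]pent-2-en-2-yl]-2,10-dimethyl-6-methylidenedodeca-2,10-dienedioate
Conditions: 17, KN(SiMe3)2, 18-crown-6, THF, −78 °C; then 16
Reagents that add atoms: none
Why: Still–Gennari olefination; the bis(trifluoroethyl) phosphonate under dissociating conditions should give the (Z)-2-methyl enoate (ester cis to the chain) needed as dienophile.

Step 11
Reactants: 18 1-ethyl 12-methyl (2Z,7S,10E)-7-[(2E)-5-[(tert-butyldimethylsilyl)oxy]pent-2-en-2-yl]-2,10-dimethyl-6-methylidenedodeca-2,10-dienedioate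
Product: 19 diallyl (2Z,7S,10E)-7-[(2E)-5-[(tert-butyldimethylsilyl)oxy]pent-2-en-2-yl]-2,10-dimethyl-6-methylidenedodeca-2,10-dienedioate
Conditions: allyl alcohol (solvent), Ti(OiPr)4 (20 mol%), 95 °C
Reagents that add atoms: allyl alcohol, C=CCO
Why: Titanium alkoxide-mediated transesterification under neutral conditions exchanges both the methyl and the ethyl ester for allyl esters, which can be removed at the end without hydrolysis of the hindered C19 ester or of the acetate.

Step 12
Reactants: 19 diallyl (2Z,7S,10E)-7-[(2E)-5-[(tert-butyldimethylsilyl)oxy]pent-2-en-2-yl]-2,10-dimethyl-6-methylidenedodeca-2,10-dienedioate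
Product: 20 diallyl (2Z,7S,10E)-7-[(2E)-5-hydroxypent-2-en-2-yl]-2,10-dimethyl-6-methylidenedodeca-2,10-dienedioate
Conditions: HF·pyridine, pyridine, THF, 0 °C → rt
Reagents that add atoms: none
Why: Fluoride cleavage of the primary silyl ether; allyl esters and alkenes are inert to buffered HF·pyridine.

Step 13
Reactants: 20 diallyl (2Z,7S,10E)-7-[(2E)-5-hydroxypent-2-en-2-yl]-2,10-dimethyl-6-methylidenedodeca-2,10-dienedioate
Product: 21 diallyl (2Z,7S,10E)-2,10-dimethyl-6-methylidene-7-[(2E)-5-oxopent-2-en-2-yl]dodeca-2,10-dienedioate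
Conditions: Dess–Martin periodinane, NaHCO3, CH2Cl2, 0 °C
Reagents that add atoms: none
Why: Buffered Dess–Martin oxidation gives the β,γ-unsaturated aldehyde without moving the trisubstituted alkene into conjugation.

Step 14
Reactants: 21 diallyl (2Z,7S,10E)-2,10-dimethyl-6-methylidene-7-[(2E)-5-oxopent-2-en-2-yl]dodeca-2,10-dienedioate
Product: 22 diallyl (2Z,7S,10E)-7-[(2E,4E)-5-[(tert-butyldimethylsilyl)oxy]penta-2,4-dien-2-yl]-2,10-dimethyl-6-methylidenedodeca-2,10-dienedioate
Conditions: TBSOTf, Et3N, Et2O, −78 → 0 °C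
Reagents that add atoms: tert-butyldimethylsilyl trifluoromethanesulfonate, CC(C)(C)[Si](C)(C)OS(=O)(=O)C(F)(F)F
Why: Soft enolization and O-silylation at the doubly activated C2 position gives the 1-silyloxy-1,3-diene with the C1=C10 geometry untouched; the new C2=C3 enol ether may form as an E/Z pair, of which the (E)-isomer shown is the reactive diene, and any adduct from the (Z)-isomer would differ only at C3, which is erased in step 16.

Step 15
Reactants: 22 diallyl (2Z,7S,10E)-7-[(2E,4E)-5-[(tert-butyldimethylsilyl)oxy]penta-2,4-dien-2-yl]-2,10-dimethyl-6-methylidenedodeca-2,10-dienedioate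
Product: 24 diallyl 3α-hydroxylabda-1,8(17),13E-triene-15,19-dioate, via silyl ether cycloadduct 23 (not isolated)
Conditions: toluene (0.01 M), BHT, Et3N (trace), 140 °C, sealed tube; then HF·pyridine, THF, 0 °C → rt
Reagents that add atoms: none
Why: Thermal intramolecular Diels–Alder reaction (type 1, 1,7,9-decatriene pattern): a concerted but asynchronous [4+2] cycloaddition in which the largest HOMO coefficient of the 1-silyloxydiene (C10) meets the largest LUMO coefficient of the enoate (C5), so that the C5–C10 bond leads and the C3–C4 bond follows. The closest known reaction type is the thermal cyclization of 1,7,9-decatrienes carrying an ester on the dienophile to trans-fused octalins, which tolerates a methyl group on the tethered diene terminus and α-substituted enoate dienophiles. Ring A closes as the new cyclohexene by the cycloaddition itself (bonds C5–C10 and C3–C4), and ring B closes in the same event by the C5–C10 bond through the four-carbon tether C6–C9, which folds as a chair. The C4/C5 relationship comes from the (Z)-geometry of the dienophile and the C10/C3 relationship from the (E,E)-geometry of the diene (both components react suprafacially), the trans ring fusion from the chair tether with the ester exo and the C4 methyl endo, and the absolute sense of all four centers from C9, whose side chain sits pseudo-equatorial and thereby avoids syn-axial contact with the hydrogens on C5 and C7. The step needs trans- over cis-fusion, attack on one π-face and reaction at C4=C5 only: the first is supported by the exo-ester preference of α-methyl acrylate-type dienophiles and the chair tether, the second by the C9 substituent, and the third by the fact that the β,β-disubstituted side-chain enoate could only add by joining two fully substituted carbons (C10 and C13) through a three-atom tether. The silyl ether 23 is cleaved in the same flask, and its α-configured C3 center (silyloxy group on the outside of the diene) need not be kept because C3 is oxidized in step 16.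

Step 16
Reactants: 24 diallyl 3α-hydroxylabda-1,8(17),13E-triene-15,19-dioate
Product: 25 diallyl 3-oxolabda-1,8(17),13E-triene-15,19-dioate
Conditions: Dess–Martin periodinane, NaHCO3, CH2Cl2, rt
Reagents that add atoms: none
Why: Dess–Martin oxidation of the allylic alcohol removes the C3 stereocenter, so both possible C3 epimers converge on one enone.

Step 17
Reactants: 25 diallyl 3-oxolabda-1,8(17),13E-triene-15,19-dioate
Product: 26 diallyl 3-oxolabda-8(17),13E-diene-15,19-dioate
Conditions: [(Ph3P)CuH]6 (0.5 equiv), toluene, H2O (3 equiv), rt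
Reagents that add atoms: none
Why: Copper hydride conjugate reduction, chemoselective for the β-unsubstituted ring enone over the isolated 8(17)-alkene, the β,β-disubstituted side-chain enoate and the allyl esters.

Step 18
Reactants: 26 diallyl 3-oxolabda-8(17),13E-diene-15,19-dioate
Product: 27 diallyl 3β-hydroxylabda-8(17),13E-diene-15,19-dioate
Conditions: NaBH4, MeOH, 0 °C
Reagents that add atoms: none
Why: Sodium borohydride reduction in which hydride should approach C3 from the α-face, away from the axial C10 methyl and the axial C4 ester on the β-face, to give the equatorial 3β-alcohol.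

Step 19
Reactants: 27 diallyl 3β-hydroxylabda-8(17),13E-diene-15,19-dioate
Product: 28 diallyl 3β-acetoxylabda-8(17),13E-diene-15,19-dioate
Conditions: Ac2O, pyridine, DMAP (cat.), rt
Reagents that add atoms: acetic anhydride, CC(=O)OC(C)=O
Why: Standard DMAP-catalyzed acetylation of the secondary alcohol.

Step 20
Reactants: 28 diallyl 3β-acetoxylabda-8(17),13E-diene-15,19-dioate
Product: 29 3β-acetoxylabda-8(17),13E-diene-15,19-dioic acid (3β-acetoxyagathic acid)
Conditions: Pd(PPh3)4 (5 mol%), morpholine, THF, rt; then dilute aq. HCl work-up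
Reagents that add atoms: none
Why: Tsuji–Trost-type deallylation: zerovalent palladium ionizes both allyl esters by alkyl–oxygen cleavage, so the hindered C19 ester is no obstacle, and morpholine traps the allyl groups while the acetate and the alkenes stay untouched.

## Compound list

1 | methyl (2E)-3,7-dimethylocta-2,6-dienoate (methyl geranate) | CC(C)=CCC/C(C)=C/C(=O)OC | starting material
2 | methyl (2E)-3-methyl-6-oxohex-2-enoate | O=CCC/C(C)=C/C(=O)OC | intermediate
3 | ethyltriphenylphosphonium iodide | CC[P+](c1ccccc1)(c1ccccc1)c1ccccc1.[I-] | starting material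
4 | (1-iodoethylidene)triphenylphosphorane (iodo ylide) | CC(I)=P(c1ccccc1)(c1ccccc1)c1ccccc1 | intermediate
5 | methyl (2E,6Z)-7-iodo-3-methylocta-2,6-dienoate | C/C(I)=C/CC/C(C)=C/C(=O)OC | intermediate
6 | 3-[(tert-butyldimethylsilyl)oxy]propanal | O=CCCO[Si](C)(C)C(C)(C)C | starting material
7 | methyl (2E,6Z)-10-[(tert-butyldimethylsilyl)oxy]-8-hydroxy-3,7-dimethyldeca-2,6-dienoate (racemic at C8) | C/C(=C/CC/C(C)=C/C(=O)OC)C(O)CCO[Si](C)(C)C(C)(C)C | intermediate
8 | methyl (2E,6Z)-10-[(tert-butyldimethylsilyl)oxy]-3,7-dimethyl-8-oxodeca-2,6-dienoate | C/C(=C/CC/C(C)=C/C(=O)OC)C(=O)CCO[Si](C)(C)C(C)(C)C | intermediate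
9 | methyl (2E,6Z,8S)-10-[(tert-butyldimethylsilyl)oxy]-8-hydroxy-3,7-dimethyldeca-2,6-dienoate | C/C(=C/CC/C(C)=C/C(=O)OC)[C@@H](O)CCO[Si](C)(C)C(C)(C)C | intermediate
10 | methyl (2E,6Z,8S)-10-[(tert-butyldimethylsilyl)oxy]-3,7-dimethyl-8-(pyridine-2-carbonyloxy)deca-2,6-dienoate | C/C(=C/CC/C(C)=C/C(=O)OC)[C@@H](OC(=O)c1ccccn1)CCO[Si](C)(C)C(C)(C)C | intermediate
11 | 2,3-dibromoprop-1-ene | C=C(Br)CBr | starting material
12 | (1,3-dioxolan-2-ylmethyl)magnesium bromide | Br[Mg]CC1OCCO1 | starting material
13 | 2-(3-bromobut-3-en-1-yl)-1,3-dioxolane | C=C(Br)CCC1OCCO1 | intermediate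
14 | [4-(1,3-dioxolan-2-yl)but-1-en-2-yl]magnesium bromide (alkenyl Grignard reagent) | C=C([Mg]Br)CCC1OCCO1 | intermediate
15 | methyl (2E,6S,7E)-10-[(tert-butyldimethylsilyl)oxy]-6-[4-(1,3-dioxolan-2-yl)but-1-en-2-yl]-3,7-dimethyldeca-2,7-dienoate | CC(C)(C)[Si](C)(C)OCC/C=C(C)/[C@@H](CC/C(C)=C/C(=O)OC)C(=C)CCC1OCCO1 | intermediate
16 | methyl (2E,6S,7E)-10-[(tert-butyldimethylsilyl)oxy]-3,7-dimethyl-6-(5-oxopent-1-en-2-yl)deca-2,7-dienoate | CC(C)(C)[Si](C)(C)OCC/C=C(C)/[C@@H](CC/C(C)=C/C(=O)OC)C(=C)CCC=O | intermediate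
17 | ethyl 2-[bis(2,2,2-trifluoroethoxy)phosphoryl]propanoate | CCOC(=O)C(C)P(=O)(OCC(F)(F)F)OCC(F)(F)F | starting material
18 | 1-ethyl 12-methyl (2Z,7S,10E)-7-[(2E)-5-[(tert-butyldimethylsilyl)oxy]pent-2-en-2-yl]-2,10-dimethyl-6-methylidenedodeca-2,10-dienedioate | CC(C)(C)[Si](C)(C)OCC/C=C(C)/[C@@H](CC/C(C)=C/C(=O)OC)C(=C)CC/C=C(C)\C(=O)OCC | intermediate
19 | diallyl (2Z,7S,10E)-7-[(2E)-5-[(tert-butyldimethylsilyl)oxy]pent-2-en-2-yl]-2,10-dimethyl-6-methylidenedodeca-2,10-dienedioate | CC(C)(C)[Si](C)(C)OCC/C=C(C)/[C@@H](CC/C(C)=C/C(=O)OCC=C)C(=C)CC/C=C(C)\C(=O)OCC=C | intermediate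
20 | diallyl (2Z,7S,10E)-7-[(2E)-5-hydroxypent-2-en-2-yl]-2,10-dimethyl-6-methylidenedodeca-2,10-dienedioate | OCC/C=C(C)/[C@@H](CC/C(C)=C/C(=O)OCC=C)C(=C)CC/C=C(C)\C(=O)OCC=C | intermediate
21 | diallyl (2Z,7S,10E)-2,10-dimethyl-6-methylidene-7-[(2E)-5-oxopent-2-en-2-yl]dodeca-2,10-dienedioate | O=CC/C=C(C)/[C@@H](CC/C(C)=C/C(=O)OCC=C)C(=C)CC/C=C(C)\C(=O)OCC=C | intermediate
22 | diallyl (2Z,7S,10E)-7-[(2E,4E)-5-[(tert-butyldimethylsilyl)oxy]penta-2,4-dien-2-yl]-2,10-dimethyl-6-methylidenedodeca-2,10-dienedioate | CC(C)(C)[Si](C)(C)O/C=C/C=C(C)/[C@@H](CC/C(C)=C/C(=O)OCC=C)C(=C)CC/C=C(C)\C(=O)OCC=C | intermediate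
23 | diallyl 3α-[(tert-butyldimethylsilyl)oxy]labda-1,8(17),13E-triene-15,19-dioate (silyl ether cycloadduct) | C=C1CC[C@@H]2[C@](C)(C=C[C@@H](O[Si](C)(C)C(C)(C)C)[C@]2(C)C(=O)OCC=C)[C@H]1CC/C(C)=C/C(=O)OCC=C | intermediate
24 | diallyl 3α-hydroxylabda-1,8(17),13E-triene-15,19-dioate | C=C1CC[C@@H]2[C@](C)(C=C[C@@H](O)[C@]2(C)C(=O)OCC=C)[C@H]1CC/C(C)=C/C(=O)OCC=C | intermediate
25 | diallyl 3-oxolabda-1,8(17),13E-triene-15,19-dioate | C=C1CC[C@@H]2[C@](C)(C=CC(=O)[C@]2(C)C(=O)OCC=C)[C@H]1CC/C(C)=C/C(=O)OCC=C | intermediate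
26 | diallyl 3-oxolabda-8(17),13E-diene-15,19-dioate | C=C1CC[C@@H]2[C@](C)(CCC(=O)[C@]2(C)C(=O)OCC=C)[C@H]1CC/C(C)=C/C(=O)OCC=C | intermediate
27 | diallyl 3β-hydroxylabda-8(17),13E-diene-15,19-dioate | C=C1CC[C@@H]2[C@](C)(CC[C@H](O)[C@]2(C)C(=O)OCC=C)[C@H]1CC/C(C)=C/C(=O)OCC=C | intermediate
28 | diallyl 3β-acetoxylabda-8(17),13E-diene-15,19-dioate | C=C1CC[C@@H]2[C@](C)(CC[C@H](OC(C)=O)[C@]2(C)C(=O)OCC=C)[C@H]1CC/C(C)=C/C(=O)OCC=C | intermediate
29 | 3β-acetoxylabda-8(17),13E-diene-15,19-dioic acid (3β-acetoxyagathic acid) | C=C1CC[C@@H]2[C@](C)(CC[C@H](OC(C)=O)[C@]2(C)C(=O)O)[C@H]1CC/C(C)=C/C(=O)O | target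

## Step count and risks

Total steps: 20. Longest linear sequence: 19 steps (steps 1–6 and 8–20; step 7 is the side branch).

Steps most likely to fail:

1. Step 15. The preference for the trans-fused, side-chain-equatorial transition state may be too small (leakage into cis-fused or facially mismatched adducts). A [1,5]-hydrogen shift from the cis methyl group of the diene may also outrun a slow cycloaddition of the trisubstituted dienophile. Fallback: replace the neutral thermal cycloaddition by an anion-accelerated, stepwise ring construction at low temperature, setting out from aldehyde 21. Treatment with KN(SiMe3)2 and 18-crown-6 in THF (−78 → −20 °C) should give the potassium dienolate, potassium (1E,3E)-dienolate of aldehyde 21 F1, in which C10 adds to C5 of the (Z)-enoate (vinylogous Michael addition, ring B). The resulting ester enolate should then add to the C3 aldehyde (aldol, ring A) before rotation about C4–C5 can scramble C4. Protonation should give 24 and possibly its C3 epimer, diallyl 3β-hydroxylabda-1,8(17),13E-triene-15,19-dioate F2. Both are oxidized under the conditions of step 16, so the fallback comes back to the route at 25.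

2. Step 8. The alkenyl nucleophile may attack the carbinol carbon directly or the picolinate carbonyl, or chirality transfer and alkene geometry may be incomplete. Fallback: change the organometallic partner and the leaving group to a catalytic boron/copper coupling, setting out from 13 and 9. Miyaura borylation of 13 (B2pin2, PdCl2(dppf), KOPh, toluene, 50 °C) should give 2-[4-(1,3-dioxolan-2-yl)but-1-en-2-yl]-4,4,5,5-tetramethyl-1,3,2-dioxaborolane F3. Alcohol 9 is converted with ClP(O)(OEt)2, pyridine and DMAP to methyl (2E,6Z,8S)-10-[(tert-butyldimethylsilyl)oxy]-8-[(diethoxyphosphoryl)oxy]-3,7-dimethyldeca-2,6-dienoate F4. Copper-catalyzed γ-selective, 1,3-anti-stereospecific allyl–alkenyl coupling of F4 with F3 (CuCl cat., KOtBu, THF, rt) should then give 15, where the route is rejoined.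

3. Step 5. The twisted (Z)-enone may be a poor substrate for the oxazaborolidine (loss of enantioselectivity), and Z to E isomerization of the enone may occur during steps 4 and 5. Fallback: skip the oxidation–reduction pair and resolve racemic 7 enzymatically. Candida antarctica lipase B with vinyl acetate in hexane at rt is expected to acylate the (8R)-enantiomer to methyl (2E,6Z,8R)-8-acetoxy-10-[(tert-butyldimethylsilyl)oxy]-3,7-dimethyldeca-2,6-dienoate F5 and leave the (8S)-alcohol. After chromatographic separation the fallback comes back to the route at 9.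

## Further compounds

F1 | step 15 | potassium (1E,3E)-dienolate of aldehyde 21 | [K+].[O-]/C=C/C=C(C)/[C@@H](CC/C(C)=C/C(=O)OCC=C)C(=C)CC/C=C(C)\C(=O)OCC=C
F2 | step 15 | diallyl 3β-hydroxylabda-1,8(17),13E-triene-15,19-dioate | C=C1CC[C@@H]2[C@](C)(C=C[C@H](O)[C@]2(C)C(=O)OCC=C)[C@H]1CC/C(C)=C/C(=O)OCC=C
F3 | step 8 | 2-[4-(1,3-dioxolan-2-yl)but-1-en-2-yl]-4,4,5,5-tetramethyl-1,3,2-dioxaborolane | C=C(CCC1OCCO1)B1OC(C)(C)C(C)(C)O1
F4 | step 8 | methyl (2E,6Z,8S)-10-[(tert-butyldimethylsilyl)oxy]-8-[(diethoxyphosphoryl)oxy]-3,7-dimethyldeca-2,6-dienoate | C/C(=C/CC/C(C)=C/C(=O)OC)[C@@H](OP(=O)(OCC)OCC)CCO[Si](C)(C)C(C)(C)C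
F5 | step 5 | methyl (2E,6Z,8R)-8-acetoxy-10-[(tert-butyldimethylsilyl)oxy]-3,7-dimethyldeca-2,6-dienoate | C/C(=C/CC/C(C)=C/C(=O)OC)[C@H](OC(C)=O)CCO[Si](C)(C)C(C)(C)C
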